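**Retrosynthetic overview**
1. Target ⇒ last, catalyst-controlled epoxidation of the Z-C1=C2 bond of a 10-membered diene; C8 ester and C13 acetate by acylation; butenolide (C7=C11, O–C6) by intramolecular Horner–Wadsworth–Emmons olefination of a C7 ketone.
2. 10-Membered carbocycle ⇐ 12-membered β-oxo lactone (ester between a carboxyl on C8 and the C9 hydroxyl) by Pd-catalysed decarboxylative ring contraction: the C8–C9 bond is made, CO2 is extruded, and C8 is set from an epimeric/enolic mixture.
3. Enabling feature: ring atoms C9 and C10 with the exocyclic methylene C14 form a 2-substituted allyl unit whose two CH2 ends become equivalent in a π-allyl; it sits next to C8, which bears oxygen and is α to C7, a ketone carbon before it becomes the β-carbon of the butenolide ring. C8 can therefore be an enolate carbon and C9 an allyl cation, tethered for a time through CO2.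
4. Lactone ⇐ crossed Claisen condensation and silver-promoted macrolactonisation; chain from carboalumination (E-C4=C5), oxalate acylation, asymmetric ketone reduction (C6), hydroxyl-directed epoxidation (C4, C5), Sonogashira coupling and semireduction (Z-diene).
5. Ring order: oxirane C4–C5 → 12-membered lactone → 10-membered carbocycle → butenolide → oxirane C1–C2.

Key step: step 12

Remark: locants C1–C15 in the names follow germacrane numbering of the target (C1–C10 ring, C1 = epoxide CH next to C10, C14 = exocyclic CH2 on C10, C15 = CH3 on C4, C12 = lactone C=O, C13 = CH2OAc). The descriptor at C6 changes from R to S in step 17 only because CIP priorities change. The sense of induction in step 4 is assumed by analogy with aryl ketones (alkenyl = large group), and the ketone catalyst of step 24 is taken as a catalogue item.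

**Step 1**
Reactants: 1 ethynyl(trimethyl)silane; 2 3-bromoprop-1-yne
Product: 3 trimethyl(penta-1,4-diyn-1-yl)silane
Conditions: EtMgBr, THF, 0 °C → rt; then CuCl (cat.), 2, 50 °C
Reagents that add atoms: none
Why: Copper-catalysed coupling of an alkynyl Grignard reagent with a propargylic bromide gives the skipped diyne that holds C1–C5, the silyl group marking the alkyne that must stay inert in step 2.

**Step 2**
Reactants: 3 trimethyl(penta-1,4-diyn-1-yl)silane
Product: 4 [(4E)-5-iodo-4-methylpent-4-en-1-yn-1-yl](trimethyl)silane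
Conditions: Me3Al, Cp2ZrCl2 (0.25 equiv), CH2Cl2, rt; then I2, THF, −30 → 0 °C
Reagents that add atoms: trimethylaluminium, C[Al](C)C; iodine, II
Why: Negishi zirconium-catalysed carboalumination adds methyl and aluminium syn and regioselectively across the terminal alkyne only, and iodinolysis with retention fixes the E-trisubstituted C4=C5 geometry that later becomes the trans-4,5-epoxide.

**Step 3**
Reactants: 4 alkenyl iodide; 5 dimethyl oxalate
Product: 6 methyl (3E)-4-methyl-2-oxo-7-(trimethylsilyl)hept-3-en-6-ynoate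
Conditions: t-BuLi (2.05 equiv), Et2O, −78 °C; cannulated into 5 (3 equiv), THF, −78 °C; aq. NH4Cl
Reagents that add atoms: none
Why: Iodine–lithium exchange with retention of alkene geometry and acylation of the alkenyllithium by excess oxalate (inverse addition, stable tetrahedral adduct at −78 °C) should give the α-keto ester without double addition.

**Step 4**
Reactants: 6 α-keto ester
Product: 7 methyl (2R,3E)-2-hydroxy-4-methyl-7-(trimethylsilyl)hept-3-en-6-ynoate
Conditions: (−)-DIP-Cl, THF, −25 °C; then MeCHO, 0 °C → rt; aq. NaHCO3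
Reagents that add atoms: none
Why: Asymmetric reduction of the α-keto ester with B-chlorodiisopinocampheylborane (boat-like hydride transfer, alkenyl as the large group) should give the (2R)-carbinol, which is C6 of the target, without touching C=C or C≡C.

**Step 5**
Reactants: 7 allylic α-hydroxy ester
Product: 8 methyl (2R)-2-hydroxy-2-{(2R,3R)-3-methyl-3-[3-(trimethylsilyl)prop-2-yn-1-yl]oxiran-2-yl}acetate
Conditions: mCPBA, NaHCO3, CH2Cl2, 0 °C
Reagents that add atoms: 3-chloroperoxybenzoic acid, OOC(=O)c1cccc(Cl)c1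
Why: Hydroxyl-directed Prilezhaev epoxidation in which A(1,3) strain with the cis methyl group holds the carbinol C–H in the alkene plane, so oxygen is delivered syn to OH and anti to the ester and sets C4 and C5 threo to C6; the silylalkyne is inert.

**Step 6**
Reactants: 8 epoxy alcohol
Product: 9 methyl (2R)-2-{(2R,3R)-3-methyl-3-[3-(trimethylsilyl)prop-2-yn-1-yl]oxiran-2-yl}-2-[(triethylsilyl)oxy]acetate
Conditions: TESCl, imidazole, DMF, 0 °C
Reagents that add atoms: chlorotriethylsilane, CC[Si](Cl)(CC)CC
Why: Standard silylation of the secondary alcohol; TES is chosen because it must later be removed beside the TBS ether at C8, and a free C6 hydroxyl would give a tetronic acid in step 11.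

**Step 7**
Reactants: 9 silylalkyne; 10 2-bromoprop-2-en-1-ol
Product: 12 methyl (2R)-2-{(2R,3R)-3-[4-(hydroxymethyl)pent-4-en-2-yn-1-yl]-3-methyloxiran-2-yl}-2-[(triethylsilyl)oxy]acetate, via terminal alkyne 11 (not isolated)
Conditions: K2CO3 (cat.), MeOH, 0 °C; solvent exchange; then 10, Pd(PPh3)4 (5 mol%), CuI (10 mol%), i-Pr2NH, THF, rt
Reagents that add atoms: none
Why: Methanolysis of the C(sp)–Si bond followed by Sonogashira coupling of the terminal alkyne with the vinyl bromide brings in C9, C10 and C14 without creating a stereocentre.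

**Step 8**
Reactants: 12 enyne alcohol
Product: 13 methyl (2R)-2-{(2R,3R)-3-[(2Z)-4-(hydroxymethyl)penta-2,4-dien-1-yl]-3-methyloxiran-2-yl}-2-[(triethylsilyl)oxy]acetate
Conditions: Zn(Cu/Ag), MeOH/H2O (1:1), 40 °C
Reagents that add atoms: none
Why: Activated-zinc semireduction of a conjugated enyne is cis-selective and does not over-reduce, which should give the Z-C1=C2 bond while epoxide, ester and silyl ether stay intact.

**Step 9**
Reactants: 14 methyl 2-[(tert-butyldimethylsilyl)oxy]acetate; 15 2-methylpropane-2-thiol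
Product: 16 S-tert-butyl 2-[(tert-butyldimethylsilyl)oxy]ethanethioate
Conditions: Me3Al, CH2Cl2, 0 °C → rt
Reagents that add atoms: none
Why: Transthioesterification of a methyl ester with dimethylaluminium tert-butylthiolate formed in the flask; no stereocentre.

**Step 10**
Reactants: 13 diene ester; 16 thioester
Product: 17 S-tert-butyl (4R)-2-[(tert-butyldimethylsilyl)oxy]-4-{(2R,3R)-3-[(2Z)-4-(hydroxymethyl)penta-2,4-dien-1-yl]-3-methyloxiran-2-yl}-3-oxo-4-[(triethylsilyl)oxy]butanethioate (C2 epimers and enol)
Conditions: 16, LDA, THF, −78 °C; then 13 (premixed with LiHMDS, 1.0 equiv), −78 → −40 °C; AcOH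
Reagents that add atoms: none
Why: Crossed Claisen condensation in which the preformed lithium thioester enolate acylates at the methyl ester (C7) and the product is protected as its enolate; C8 forms without control because step 12 erases it.

**Step 11**
Reactants: 17 β-keto thioester
Product: 18 12-membered β-oxo lactone (ester C8–C(=O)–O–C9; (4R,5R)-epoxide, (6R)-OTES, 7-oxo, 8-OTBS as epimers/enol, 1Z-ene, 10(14)-methylidene)
Conditions: AgOCOCF3, Na2HPO4, THF, 1 mM (syringe pump), rt, dark
Reagents that add atoms: none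
Why: Silver(I)-promoted acylation of an alcohol by a β-keto thioester (thiophilic activation) should close the 12-membered lactone under buffered neutral conditions at high dilution.

**Step 12**
Reactants: 18 12-membered β-oxo lactone
Product: 19 (4R,5R,6R,8S)-8-[(tert-butyldimethylsilyl)oxy]-4,5-epoxy-6-[(triethylsilyl)oxy]-11,12,13-trinorgermacra-1Z,10(14)-dien-7-one
Conditions: Pd2(dba)3 (5 mol%), t-BuPHOX (12.5 mol%, enantiomer chosen for (8S)-19), THF, 1 mM, 30 °C
Reagents that add atoms: none
Why: Proposed new method: Pd(0) ionises the allylic C9–O bond of the lactone to a π-allylpalladium/β-oxo-carboxylate ion pair, CO2 is lost, and the resulting C7(O)=C8 enolate carbon bonds to an allyl terminus, which contracts the 12-membered lactone to the 10-membered carbocycle; the closest known reaction type is the Tsuji-type decarboxylative allylation (palladium variant of the Carroll rearrangement) of acyclic allyl β-keto esters and of α-oxygenated enol carbonates, which has not been used as a ring contraction of a macrolactone. The only ring closed is the carbocycle, by intramolecular allylic alkylation (C8 onto the allyl terminus, 10-membered, the former ester carbon and oxygen leaving the ring as CO2). Because the 2-substituted π-allyl has two CH2 termini (C9 and C14), attack at either end gives the same product and regenerates the exocyclic methylene, so no regiochemical question arises. C8 is the only new stereocentre: it forms from a planar enolate, so the C8 epimers and the enol of 18 converge, and its configuration should be fixed by the t-BuPHOX–palladium enolate in the inner-sphere C–C bond formation (ligand control, as in decarboxylative asymmetric allylation of α-oxygenated ketone enolates). The step needs C- over O-allylation and ring closure over intermolecular coupling or protonation, which the tethered ion pair at 1 mM, the lack of β-hydrogens on the π-allyl (C1 is sp2) and the regiospecific birth of the enolate at C8 (never at C6, so no β-elimination of the 4,5-epoxide) should secure. The 4,5-epoxide is not vinylic and both silyl ethers are inert to Pd(0).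

**Step 13**
Reactants: 19 ten-membered ketone
Product: 20 (4R,5R,6R,8S)-8-[(tert-butyldimethylsilyl)oxy]-4,5-epoxy-6-hydroxy-11,12,13-trinorgermacra-1Z,10(14)-dien-7-one
Conditions: HF·pyridine, pyridine, THF, 0 °C
Reagents that add atoms: none
Why: Selective desilylation, the triethylsilyl ether being cleaved far faster than the bulkier TBS ether, frees the C6 hydroxyl only.

**Step 14**
Reactants: 21 benzyl 2-(diethoxyphosphoryl)acetate; 22 (chloromethoxy)tri(propan-2-yl)silane
Product: 23 benzyl 2-(diethoxyphosphoryl)-3-{[tri(propan-2-yl)silyl]oxy}propanoate (racemic)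
Conditions: NaH (1.0 equiv), THF, 0 °C; then 22, 0 °C → rt
Reagents that add atoms: none
Why: C-Alkylation of the sodium phosphonoacetate anion with a reactive α-chloro ether introduces the protected C13 hydroxymethyl group; the product is less acidic than the starting phosphonate and should not be deprotonated again.

**Step 15**
Reactants: 23 benzyl ester
Product: 24 2-(diethoxyphosphoryl)-3-{[tri(propan-2-yl)silyl]oxy}propanoic acid
Conditions: H2 (1 atm), 10% Pd/C, EtOAc, rt
Reagents that add atoms: none
Why: Hydrogenolysis of the benzyl ester gives the acid under neutral conditions, which avoids β-elimination of the silyloxy group.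

**Step 16**
Reactants: 20 α-hydroxy ketone; 24 phosphono acid
Product: 25 6-O-[2-(diethoxyphosphoryl)-3-(triisopropylsilyloxy)propanoyl] ester of 20 (epimers at the phosphonate carbon)
Conditions: EDC·HCl, DMAP (cat.), CH2Cl2, 0 °C
Reagents that add atoms: none
Why: Steglich esterification of the secondary α-ketol with retention at C6.

**Step 17**
Reactants: 25 phosphonate ester
Product: 26 (4R,5R,6S,8S)-8-[(tert-butyldimethylsilyl)oxy]-4,5-epoxy-13-[(triisopropylsilyl)oxy]germacra-1Z,7(11),10(14)-trien-12,6-olide
Conditions: LiCl, DBU, MeCN, 0 °C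
Reagents that add atoms: none
Why: Intramolecular Horner–Wadsworth–Emmons reaction (Masamune–Roush conditions) of the lithium-chelated phosphonate onto the C7 ketone closes the five-membered lactone and creates the tetrasubstituted C7=C11 bond, the fast 5-ring closure being expected to outrun enolisation toward C6 or C8.

**Step 18**
Reactants: 26 bis-silyl ether
Product: 27 (4R,5R,6S,8S)-4,5-epoxy-8,13-dihydroxygermacra-1Z,7(11),10(14)-trien-12,6-olide
Conditions: HF·pyridine, pyridine, THF, 0 °C → rt
Reagents that add atoms: none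
Why: Fluoride-mediated cleavage of the secondary TBS and primary TIPS ethers, buffered with pyridine to spare the trisubstituted epoxide.

**Step 19**
Reactants: 27 diol
Product: 28 (4R,5R,6S,8S)-13-acetoxy-4,5-epoxy-8-hydroxygermacra-1Z,7(11),10(14)-trien-12,6-olide
Conditions: AcCl (1.05 equiv), 2,4,6-collidine, CH2Cl2, −78 °C
Reagents that add atoms: acetyl chloride, CC(Cl)=O
Why: Kinetically selective acylation of the primary allylic C13 hydroxyl over the hindered secondary C8 hydroxyl.

**Step 20**
Reactants: 29 ethyl 2-(hydroxymethyl)prop-2-enoate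
Product: 30 ethyl 2-{[(tert-butyldimethylsilyl)oxy]methyl}prop-2-enoate
Conditions: TBSCl, imidazole, DMF, rt
Reagents that add atoms: tert-butyl(chloro)dimethylsilane, CC(C)(C)[Si](C)(C)Cl
Why: Standard silylation of a primary alcohol.

**Step 21**
Reactants: 30 silyl ether ester
Product: 31 2-{[(tert-butyldimethylsilyl)oxy]methyl}prop-2-enoic acid
Conditions: LiOH, THF/H2O, 0 °C → rt; then 1 M HCl to pH 4
Reagents that add atoms: lithium hydroxide, [Li+].[OH-]
Why: Saponification of the ethyl ester, which the primary TBS ether should survive.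

**Step 22**
Reactants: 28 C8 alcohol; 31 protected acrylic acid
Product: 32 (4R,5R,6S,8S)-13-acetoxy-8-(2-{[(tert-butyldimethylsilyl)oxy]methyl}acryloyloxy)-4,5-epoxygermacra-1Z,7(11),10(14)-trien-12,6-olide
Conditions: EDC·HCl, DMAP, CH2Cl2, 0 °C → rt
Reagents that add atoms: none
Why: Steglich esterification of the C8 hydroxyl with retention of configuration.

**Step 23**
Reactants: 32 silyl ether
Product: 33 (4R,5R,6S,8S)-13-acetoxy-4,5-epoxy-8-[2-(hydroxymethyl)acryloyloxy]germacra-1Z,7(11),10(14)-trien-12,6-olide
Conditions: HF·pyridine, pyridine, THF, 0 °C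
Reagents that add atoms: none
Why: Desilylation of the primary allylic TBS ether under buffered conditions that acetate, lactone and epoxide should tolerate; it is placed before the acid-labile vinyl epoxide exists.

**Step 24**
Reactants: 33 diene
Product: 34 (1R,2S,4R,5R,6S,8S)-13-acetoxy-1,2:4,5-diepoxy-8-[2-(hydroxymethyl)acryloyloxy]germacra-7(11),10(14)-dien-12,6-olide (CNP0233746.1)
Conditions: D-glucose-derived N-(4-ethylphenyl)oxazolidinone ketone (0.3 equiv), Oxone, K2CO3, DME/dimethoxymethane, aq. buffer pH 8, −10 → 0 °C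
Reagents that add atoms: potassium peroxymonosulfate (Oxone), [K+].[O-]S(=O)(=O)OO
Why: Shi epoxidation with a chiral dioxirane of the type known to oxidise the cis double bond of conjugated cis-dienes regioselectively and stereospecifically to vinyl cis-epoxides; the catalyst places the vinyl substituent (C10=C14) next to its oxazolidinone ring, which should give the (1R,2S)-epoxide, and the electron-poor acrylate and butenolide alkenes should not react.

**Compound list**
1 | ethynyl(trimethyl)silane | C[Si](C)(C)C#C | starting material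
2 | 3-bromoprop-1-yne | BrCC#C | starting material
3 | trimethyl(penta-1,4-diyn-1-yl)silane | C[Si](C)(C)C#CCC#C | intermediate
4 | [(4E)-5-iodo-4-methylpent-4-en-1-yn-1-yl](trimethyl)silane | C[Si](C)(C)C#CC/C(C)=C/I | intermediate
5 | dimethyl oxalate | COC(=O)C(=O)OC | starting material
6 | methyl (3E)-4-methyl-2-oxo-7-(trimethylsilyl)hept-3-en-6-ynoate | COC(=O)C(=O)/C=C(\C)CC#C[Si](C)(C)C | intermediate
7 | methyl (2R,3E)-2-hydroxy-4-methyl-7-(trimethylsilyl)hept-3-en-6-ynoate | COC(=O)[C@H](O)/C=C(\C)CC#C[Si](C)(C)C | intermediate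
8 | methyl (2R)-2-hydroxy-2-{(2R,3R)-3-methyl-3-[3-(trimethylsilyl)prop-2-yn-1-yl]oxiran-2-yl}acetate | C[Si](C)(C)C#CC[C@@]1(C)O[C@@H]1[C@@H](O)C(=O)OC | intermediate
9 | methyl (2R)-2-{(2R,3R)-3-methyl-3-[3-(trimethylsilyl)prop-2-yn-1-yl]oxiran-2-yl}-2-[(triethylsilyl)oxy]acetate | C[Si](C)(C)C#CC[C@@]1(C)O[C@@H]1[C@@H](O[Si](CC)(CC)CC)C(=O)OC | intermediate
10 | 2-bromoprop-2-en-1-ol | OCC(Br)=C | starting material
11 | methyl (2R)-2-[(2R,3R)-3-methyl-3-(prop-2-yn-1-yl)oxiran-2-yl]-2-[(triethylsilyl)oxy]acetate | C#CC[C@@]1(C)O[C@@H]1[C@@H](O[Si](CC)(CC)CC)C(=O)OC | intermediate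
12 | methyl (2R)-2-{(2R,3R)-3-[4-(hydroxymethyl)pent-4-en-2-yn-1-yl]-3-methyloxiran-2-yl}-2-[(triethylsilyl)oxy]acetate | C=C(CO)C#CC[C@@]1(C)O[C@@H]1[C@@H](O[Si](CC)(CC)CC)C(=O)OC | intermediate
13 | methyl (2R)-2-{(2R,3R)-3-[(2Z)-4-(hydroxymethyl)penta-2,4-dien-1-yl]-3-methyloxiran-2-yl}-2-[(triethylsilyl)oxy]acetate | C=C(CO)/C=C\C[C@@]1(C)O[C@@H]1[C@@H](O[Si](CC)(CC)CC)C(=O)OC | intermediate
14 | methyl 2-[(tert-butyldimethylsilyl)oxy]acetate | COC(=O)CO[Si](C)(C)C(C)(C)C | starting material
15 | 2-methylpropane-2-thiol | CC(C)(C)S | starting material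
16 | S-tert-butyl 2-[(tert-butyldimethylsilyl)oxy]ethanethioate | CC(C)(C)SC(=O)CO[Si](C)(C)C(C)(C)C | intermediate
17 | S-tert-butyl (4R)-2-[(tert-butyldimethylsilyl)oxy]-4-{(2R,3R)-3-[(2Z)-4-(hydroxymethyl)penta-2,4-dien-1-yl]-3-methyloxiran-2-yl}-3-oxo-4-[(triethylsilyl)oxy]butanethioate (C2 epimers) | C=C(CO)/C=C\C[C@@]1(C)O[C@@H]1[C@@H](O[Si](CC)(CC)CC)C(=O)C(O[Si](C)(C)C(C)(C)C)C(=O)SC(C)(C)C | intermediate
18 | 12-membered β-oxo lactone: (4R,5R)-4,5-epoxy-6R-(triethylsilyloxy)-7-oxo-8-(tert-butyldimethylsilyloxy)-1Z-ene-10(14)-methylidene chain C9→C8 closed by the ester C8–C(=O)–O–C9 (C8 epimers) | O=C1OCC(=C)/C=C\C[C@@]2(C)O[C@@H]2[C@@H](O[Si](CC)(CC)CC)C(=O)C1O[Si](C)(C)C(C)(C)C | intermediate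
19 | (4R,5R,6R,8S)-8-[(tert-butyldimethylsilyl)oxy]-4,5-epoxy-6-[(triethylsilyl)oxy]-11,12,13-trinorgermacra-1Z,10(14)-dien-7-one | CC(C)(C)[Si](C)(C)O[C@H]1CC(=C)/C=C\C[C@@]2(C)O[C@@H]2[C@@H](O[Si](CC)(CC)CC)C1=O | intermediate
20 | (4R,5R,6R,8S)-8-[(tert-butyldimethylsilyl)oxy]-4,5-epoxy-6-hydroxy-11,12,13-trinorgermacra-1Z,10(14)-dien-7-one | CC(C)(C)[Si](C)(C)O[C@H]1CC(=C)/C=C\C[C@@]2(C)O[C@@H]2[C@@H](O)C1=O | intermediate
21 | benzyl 2-(diethoxyphosphoryl)acetate | CCOP(=O)(CC(=O)OCc1ccccc1)OCC | starting material
22 | (chloromethoxy)tri(propan-2-yl)silane | CC(C)[Si](OCCl)(C(C)C)C(C)C | starting material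
23 | benzyl 2-(diethoxyphosphoryl)-3-{[tri(propan-2-yl)silyl]oxy}propanoate | CCOP(=O)(OCC)C(CO[Si](C(C)C)(C(C)C)C(C)C)C(=O)OCc1ccccc1 | intermediate
24 | 2-(diethoxyphosphoryl)-3-{[tri(propan-2-yl)silyl]oxy}propanoic acid | OC(=O)C(CO[Si](C(C)C)(C(C)C)C(C)C)P(=O)(OCC)OCC | intermediate
25 | 6-O-[2-(diethoxyphosphoryl)-3-(triisopropylsilyloxy)propanoyl] ester of 20 | CC(C)(C)[Si](C)(C)O[C@H]1CC(=C)/C=C\C[C@@]2(C)O[C@@H]2[C@@H](OC(=O)C(CO[Si](C(C)C)(C(C)C)C(C)C)P(=O)(OCC)OCC)C1=O | intermediate
26 | (4R,5R,6S,8S)-8-[(tert-butyldimethylsilyl)oxy]-4,5-epoxy-13-[(triisopropylsilyl)oxy]germacra-1Z,7(11),10(14)-trien-12,6-olide | CC(C)(C)[Si](C)(C)O[C@H]1CC(=C)/C=C\C[C@@]2(C)O[C@@H]2[C@H]2OC(=O)C(CO[Si](C(C)C)(C(C)C)C(C)C)=C12 | intermediate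
27 | (4R,5R,6S,8S)-4,5-epoxy-8,13-dihydroxygermacra-1Z,7(11),10(14)-trien-12,6-olide | O[C@H]1CC(=C)/C=C\C[C@@]2(C)O[C@@H]2[C@H]2OC(=O)C(CO)=C12 | intermediate
28 | (4R,5R,6S,8S)-13-acetoxy-4,5-epoxy-8-hydroxygermacra-1Z,7(11),10(14)-trien-12,6-olide | O[C@H]1CC(=C)/C=C\C[C@@]2(C)O[C@@H]2[C@H]2OC(=O)C(COC(C)=O)=C12 | intermediate
29 | ethyl 2-(hydroxymethyl)prop-2-enoate | C=C(CO)C(=O)OCC | starting material
30 | ethyl 2-{[(tert-butyldimethylsilyl)oxy]methyl}prop-2-enoate | C=C(CO[Si](C)(C)C(C)(C)C)C(=O)OCC | intermediate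
31 | 2-{[(tert-butyldimethylsilyl)oxy]methyl}prop-2-enoic acid | C=C(CO[Si](C)(C)C(C)(C)C)C(=O)O | intermediate
32 | (4R,5R,6S,8S)-13-acetoxy-8-(2-{[(tert-butyldimethylsilyl)oxy]methyl}acryloyloxy)-4,5-epoxygermacra-1Z,7(11),10(14)-trien-12,6-olide | C=C(CO[Si](C)(C)C(C)(C)C)C(=O)O[C@H]1CC(=C)/C=C\C[C@@]2(C)O[C@@H]2[C@H]2OC(=O)C(COC(C)=O)=C12 | intermediate
33 | (4R,5R,6S,8S)-13-acetoxy-4,5-epoxy-8-[2-(hydroxymethyl)acryloyloxy]germacra-1Z,7(11),10(14)-trien-12,6-olide | C=C(CO)C(=O)O[C@H]1CC(=C)/C=C\C[C@@]2(C)O[C@@H]2[C@H]2OC(=O)C(COC(C)=O)=C12 | intermediate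
34 | (1R,2S,4R,5R,6S,8S)-13-acetoxy-1,2:4,5-diepoxy-8-[2-(hydroxymethyl)acryloyloxy]germacra-7(11),10(14)-dien-12,6-olide | C=C(CO)C(=O)O[C@H]1CC(=C)[C@H]2O[C@H]2C[C@@]2(C)O[C@@H]2[C@H]2OC(=O)C(COC(C)=O)=C12 | target

**Step count**
Total: 24 steps. Longest linear sequence: 19 steps (1–8, 10–13, 16–19, 22–24).

**Steps most likely to fail**

1. Step 12 (Proposed new method). After ionisation the palladium allyl and the enolate may not recombine inside the ring, so protonation, O-allylation or intermolecular allylation to oligomers could take over; facial selectivity at C8 may also be low. The fallback uses known chemistry and closes the ring directly instead of by contraction. It sets out from 17: the C9 hydroxyl is converted into the allylic methyl carbonate F1 (ClCO2Me, pyridine, CH2Cl2, 0 °C). Pd(PPh3)4 in THF at high dilution ionises the carbonate, the released methoxide deprotonates the β-keto thioester, and the soft enolate closes the ten-membered ring by Tsuji–Trost allylic alkylation to the α-allylated β-keto thioester F2. Silver trifluoroacetate in wet THF hydrolyses the thioester to the β-keto acid F3, which loses CO2 on warming and comes back to the route at 19; C8 is then set by ketonisation and would be equilibrated or separated at that point.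

2. Step 24. The macrocycle may oppose the facial preference of the catalyst, or oxygen may also be transferred to the C10=C14 bond. The fallback moves the epoxidation two steps forward and relies on substrate control. It sets out from 28: dimethyldioxirane (acetone/CH2Cl2, −40 °C; concerted, hence stereospecific), with the free C8 hydroxyl as a hydrogen-bond handle, would give the epoxy alcohol F4. Esterification with 31 (EDC, DMAP) would give F5, and fluoride buffered with acetic acid (TBAF/AcOH, THF, 0 °C), which spares the vinyl epoxide, comes back to the route at 34.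

3. Step 10. The hindered thioester enolate may add slowly to the α-silyloxy ester, leaving time for enolate decomposition (ketene formation) and transacylation by the C9 alkoxide. The fallback sets out from 13: the ester is first converted into the Weinreb amide F6 (MeNHOMe·HCl, i-PrMgCl, THF, −20 °C). Addition of the lithium enolate of 16 then stops at the chelated tetrahedral intermediate and comes back to the route at 17 on acidic work-up.

**Further compounds**
F1 | step 12 | methyl carbonate of 17 at the C9 oxygen | C=C(COC(=O)OC)/C=C\C[C@@]1(C)O[C@@H]1[C@@H](O[Si](CC)(CC)CC)C(=O)C(O[Si](C)(C)C(C)(C)C)C(=O)SC(C)(C)C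
F2 | step 12 | 8-[(tert-butylsulfanyl)carbonyl] derivative of 19 (C8 quaternary, configuration open) | CC(C)(C)SC(=O)C1(O[Si](C)(C)C(C)(C)C)CC(=C)/C=C\C[C@@]2(C)O[C@@H]2[C@@H](O[Si](CC)(CC)CC)C1=O
F3 | step 12 | 8-carboxylic acid derived from F2 | OC(=O)C1(O[Si](C)(C)C(C)(C)C)CC(=C)/C=C\C[C@@]2(C)O[C@@H]2[C@@H](O[Si](CC)(CC)CC)C1=O
F4 | step 24 | (1R,2S)-1,2-epoxide of 28 | O[C@H]1CC(=C)[C@H]2O[C@H]2C[C@@]2(C)O[C@@H]2[C@H]2OC(=O)C(COC(C)=O)=C12
F5 | step 24 | (1R,2S)-1,2-epoxide of 32 | C=C(CO[Si](C)(C)C(C)(C)C)C(=O)O[C@H]1CC(=C)[C@H]2O[C@H]2C[C@@]2(C)O[C@@H]2[C@H]2OC(=O)C(COC(C)=O)=C12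
F6 | step 10 | N-methoxy-N-methylamide corresponding to ester 13 | C=C(CO)/C=C\C[C@@]1(C)O[C@@H]1[C@@H](O[Si](CC)(CC)CC)C(=O)N(C)OC
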